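**Retrosynthetic overview**

1. Enabling feature: ring B (O-1, C-2, C-3, C-4, C-4a, C-8a) is a cyclic vinylogous ester O-1–C-8a=C-4a–C-4=O and ring A (C-4a, C-5, C-6, O-7, C-8, C-8a) a δ-lactone on the same C-4a=C-8a alkene. The bicycle is therefore the twofold condensed form (loss of water and of methanol) of an open 2,4-dioxo ester with hydroxyls at C-2 and C-6. Capping C-4 with the C-6 oxygen instead gives an isomeric 3-oxalyl-4,5-dihydrofuran in which C-3 is a vinylogously acidic methyl group.
2. Key disconnection: C-2–C-3 and O-1–C-8a, to octanal and the exo-methylene dienol silane of that dihydrofuran (formal oxa-[4+2] by enantioselective vinylogous Mukaiyama aldol addition and hemiketalisation). Acid in the same flask opens the dihydrofuran and closes ring B, then ring A.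
3. The dihydrofuran keto ester comes from C-acylation of (2R)-2-decyl-5-methyl-2,3-dihydrofuran with methyl chlorooxoacetate, the enol ether from cyclodehydration of (5R)-5-hydroxypentadecan-2-one, and that from (R)-1,2-epoxydodecane and 2-methylallylmagnesium chloride followed by ozonolysis.
4. Ring order: temporary dihydrofuran (step 3), then ring B and ring A in step 6, where the temporary ring is opened again.
5. Stereocentres: C-6 is bought with the epoxide and its C–O bond is never broken; C-2 is set by the chiral titanium–BINOL catalyst in step 6.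

Key step: step 6

Remark: target locants are those of pyrano[3,4-b]pyran (O-1, C-2 heptyl, C-4 ketone, C-6 decyl, O-7, C-8 lactone carbonyl). The dienol silane is used as the mixture of isomers at its exocyclic C=C(OSi) bond, whose geometry is erased in step 6.

**Route**

Step 1
Reactants: 1 (R)-1,2-epoxydodecane; 2 2-methylallylmagnesium chloride
Product: 3 (5R)-2-methylpentadec-1-en-5-ol
Conditions: CuI (5 mol%), THF, −30 → 0 °C; then cold 1 M HCl
Reagents that add atoms: none
Why: The CuI-catalysed Grignard opening of a terminal epoxide should occur by SN2 attack at the unsubstituted carbon, so the C–O bond of the stereocentre is untouched and the (R) configuration of 1 is carried into 3.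

Step 2
Reactants: 3 (5R)-2-methylpentadec-1-en-5-ol
Product: 4 (5R)-5-hydroxypentadecan-2-one
Conditions: O3, CH2Cl2–MeOH, −78 °C; Me2S, −78 °C → rt
Reagents that add atoms: ozone ([O-][O+]=O)
Why: Ozonolysis of the 1,1-disubstituted alkene with reductive work-up should cleave only the C=C bond to the methyl ketone, the secondary alcohol and its stereocentre being inert to ozone at −78 °C.

Step 3
Reactants: 4 (5R)-5-hydroxypentadecan-2-one
Product: 6 (2R)-2-decyl-5-methyl-2,3-dihydrofuran, via lactol 5 (not isolated)
Conditions: PPTS (2 mol%), PhMe, reflux, azeotropic removal of water; K2CO3, filtration through basic alumina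
Reagents that add atoms: none
Why: Acid-catalysed cyclodehydration of a γ-hydroxy ketone through its lactol should give the cyclic enol ether, the endocyclic trisubstituted isomer being the thermodynamic one under these equilibrating conditions, and the C–O bond at the stereocentre is not broken.

Step 4
Reactants: 6 (2R)-2-decyl-5-methyl-2,3-dihydrofuran; 7 methyl chlorooxoacetate
Product: 8 methyl 2-[(5R)-5-decyl-2-methyl-4,5-dihydrofuran-3-yl]-2-oxoacetate
Conditions: pyridine (1.5 equiv), CH2Cl2, −20 → 0 °C
Reagents that add atoms: none
Why: C-Acylation of an electron-rich enol ether by an oxalyl chloride (a Friedel–Crafts-type addition–elimination known for vinyl ethers and dihydrofurans) should occur at the β-carbon, the only nucleophilic ring carbon of 6, and loss of a proton to pyridine restores the enol ether as a vinylogous ester, which places the oxalyl unit regiospecifically on the future C-4a.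

Step 5
Reactants: 8 methyl 2-[(5R)-5-decyl-2-methyl-4,5-dihydrofuran-3-yl]-2-oxoacetate
Product: 9 methyl 2-[(5R)-5-decyl-2-methylideneoxolan-3-ylidene]-2-[(trimethylsilyl)oxy]acetate
Conditions: TMSOTf (1.3 equiv), Et3N (2 equiv), Et2O, 0 °C; decanted from the ammonium salt, concentrated, used crude
Reagents that add atoms: trimethylsilyl trifluoromethanesulfonate (C[Si](C)(C)OS(=O)(=O)C(F)(F)F)
Why: Soft enolisation should silylate the ketone oxygen of the vinylogous ester and remove a hydrogen of the 2-methyl group, the only proton whose loss neutralises the resulting cation because the other flank of the ketone is the ester, giving the cross-conjugated exo-methylene dienol silane as in the γ-enolisation of 6-methyl-1,3-dioxin-4-ones.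

Step 6
Reactants: 9 methyl 2-[(5R)-5-decyl-2-methylideneoxolan-3-ylidene]-2-[(trimethylsilyl)oxy]acetate; 10 octanal
Product: 14 (2S,6R)-6-decyl-2-heptyl-2,3,5,6-tetrahydro-4H,8H-pyrano[3,4-b]pyran-4,8-dione, via silyl aldol adduct 11 (not isolated), via bicyclic hemiketal 12 (not isolated), via ring-B hydroxy ester 13 (not isolated)
Conditions: Ti(OiPr)4 (10 mol%), (R)-BINOL (20 mol%), 4 Å MS, Et2O, −20 °C; then TFA–H2O (9:1), CH2Cl2, 0 °C → rt
Reagents that add atoms: water (O)
Why: Proposed new method: the terminal methylidene carbon of 9 (future C-3), activated by both the ring oxygen on C-4 and the silyloxy group on C-8a, should add to titanium-bound octanal in an open vinylogous Mukaiyama aldol transition state to give 11 (C-2–C-3 bond); wet TFA then exchanges the silyl ether for hemiketal 12 by closure of the C-2 oxygen on the C-8a ketone (O-1–C-8a bond), acid-catalysed dehydration–rehydration across C-8a/C-4a/C-4 moves the water from C-8a to C-4 and expels the C-6 oxygen (opening of the temporary dihydrofuran) to give 13, and 13 lactonises with loss of methanol to 14. The closest known reaction types are the catalytic enantioselective vinylogous Mukaiyama aldol addition of exo-methylene dienol silanes from 1,3-dioxin-4-ones to aliphatic aldehydes, the aldol–acid cyclodehydration route to 2,3-dihydro-4H-pyran-4-ones from 1-alkoxy-3-silyloxy dienes (formal hetero-Diels–Alder reaction) and the acid hydrolysis of 3-acyl-4,5-dihydrofurans; only their union into one ring transposition is new. Ring B closes by 6-exo-trig hemiketalisation followed by dehydration, and ring A by 6-exo-trig transesterification of the C-6 hydroxyl with the C-8 ester, which the C-4a=C-8a alkene holds cis. C-2 is set by the catalyst alone, (R)-BINOL being the antipode expected from the usual sense of this catalyst family to expose the Re face of octanal (which gives 2S), since the C-6 stereocentre is too remote to interfere; C-6 keeps its configuration because its C–O bond is never broken. The step needs γ- over α-attack of the dienol silane, secured by the fully substituted α-carbon C-4a, and it needs the six-membered capping by the C-2 oxygen to win over return to five-membered dihydrofurans, secured by water keeping all furan forms reversible while lactonisation with loss of methanol drains the equilibrium to the bicycle.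

**Compound list**

1 | (R)-1,2-epoxydodecane | CCCCCCCCCC[C@@H]1CO1 | starting material
2 | 2-methylallylmagnesium chloride | CC(=C)C[Mg]Cl | starting material
3 | (5R)-2-methylpentadec-1-en-5-ol | CCCCCCCCCC[C@@H](O)CCC(C)=C | intermediate
4 | (5R)-5-hydroxypentadecan-2-one | CCCCCCCCCC[C@@H](O)CCC(C)=O | intermediate
5 | (5R)-5-decyl-2-methyloxolan-2-ol (lactol, both C-2 epimers) | CCCCCCCCCC[C@@H]1CCC(C)(O)O1 | intermediate
6 | (2R)-2-decyl-5-methyl-2,3-dihydrofuran | CCCCCCCCCC[C@@H]1CC=C(C)O1 | intermediate
7 | methyl chlorooxoacetate | COC(=O)C(Cl)=O | starting material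
8 | methyl 2-[(5R)-5-decyl-2-methyl-4,5-dihydrofuran-3-yl]-2-oxoacetate | CCCCCCCCCC[C@@H]1CC(C(=O)C(=O)OC)=C(C)O1 | intermediate
9 | methyl 2-[(5R)-5-decyl-2-methylideneoxolan-3-ylidene]-2-[(trimethylsilyl)oxy]acetate (mixture of C=C isomers) | CCCCCCCCCC[C@@H]1CC(=C(O[Si](C)(C)C)C(=O)OC)C(=C)O1 | intermediate
10 | octanal | CCCCCCCC=O | starting material
11 | methyl 2-{(5R)-5-decyl-2-[(2S)-2-[(trimethylsilyl)oxy]nonyl]-4,5-dihydrofuran-3-yl}-2-oxoacetate | CCCCCCCCCC[C@@H]1CC(C(=O)C(=O)OC)=C(C[C@H](CCCCCCC)O[Si](C)(C)C)O1 | intermediate
12 | methyl (2R,6S)-2-decyl-6-heptyl-4-hydroxy-2,3,6,7-tetrahydro-4H-furo[3,2-c]pyran-4-carboxylate (both C-4 epimers) | CCCCCCCCCC[C@@H]1CC2=C(C[C@H](CCCCCCC)OC2(O)C(=O)OC)O1 | intermediate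
13 | methyl (2S)-2-heptyl-5-[(2R)-2-hydroxydodecyl]-4-oxo-3,4-dihydro-2H-pyran-6-carboxylate | CCCCCCCCCC[C@@H](O)CC1=C(C(=O)OC)O[C@@H](CCCCCCC)CC1=O | intermediate
14 | (2S,6R)-6-decyl-2-heptyl-2,3,5,6-tetrahydro-4H,8H-pyrano[3,4-b]pyran-4,8-dione | CCCCCCCCCC[C@@H]1CC2=C(O[C@@H](CCCCCCC)CC2=O)C(=O)O1 | target

**Summary**

Total step count: 6. Longest linear sequence: 6 steps (1 to 14).

**Steps most likely to fail**

Step 6. The acid-triggered transposition may stall at five-membered dihydrofuran isomers, or be drained by elimination of the aldol hydroxyl before the six-membered closure. Catalyst turnover may also be slowed by chelation of titanium by the α-keto ester. The fallback uses known chemistry and closes ring A before the aldol event; it sets out from 4 and comes back at 14. 4 is acylated on oxygen with 7 (pyridine, CH2Cl2, 0 °C) to give methyl (5R)-2-oxopentadecan-5-yl oxalate F1. LiN(SiMe3)2 (THF, −78 → 0 °C) then effects the intramolecular Claisen (Dieckmann) condensation of the internal ketone enolate on the distal oxalate carbonyl, the only mode that gives a six-membered ring, to (6R)-4-acetyl-6-decyl-3-hydroxy-5,6-dihydro-2H-pyran-2-one F2. TMSOTf/Et3N converts this into the bis(silyloxy)diene (6R)-6-decyl-3-[(trimethylsilyl)oxy]-4-{1-[(trimethylsilyl)oxy]ethenyl}-5,6-dihydro-2H-pyran-2-one F3. The Ti(OiPr)4/(R)-BINOL-catalysed Mukaiyama aldol addition of this diene to 10 should give (6R)-6-decyl-3-[(trimethylsilyl)oxy]-4-{(3S)-3-[(trimethylsilyl)oxy]decanoyl}-5,6-dihydro-2H-pyran-2-one F4, and TFA in CH2Cl2 closes ring B by the ordinary cyclodehydration of a δ-hydroxy 1,3-dicarbonyl compound to give 14.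

Step 4. Protonation of the enol ether by the pyridinium chloride that builds up, followed by hydrolysis or oligomerisation, may outrun C-acylation, and any exocyclic enol-ether tautomer would be acylated at the methyl carbon. The fallback builds the ring with the C-3 substituent already marked by a halogen; it sets out from 1 and comes back at 8. 1 is opened with 1-propynyllithium and BF3·OEt2 (THF, −78 °C) to (5R)-pentadec-2-yn-5-ol F5. Iodine and NaHCO3 (MeCN, 0 °C) should effect the 5-endo-dig iodocyclisation to (2R)-2-decyl-4-iodo-5-methyl-2,3-dihydrofuran F6. Iodine–lithium exchange (tert-butyllithium, Et2O, −78 °C) and addition of the vinyllithium to excess dimethyl oxalate then gives 8.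

Step 3. The dehydration may stop at the lactol or its anhydro dimers, or the acid-sensitive enol ether may oligomerise at reflux. The fallback replaces protic dehydration by an aprotic, base-buffered elimination; it sets out from 4 and comes back at 6. 4 is converted with MeOH, HC(OMe)3 and PPTS into the cyclic methyl ketal (5R)-5-decyl-2-methoxy-2-methyloxolane F7. TMSOTf and iPr2NEt (CH2Cl2, −20 °C) then eliminate methanol from this ketal to give 6, any exocyclic isomer being equilibrated with a trace of PPTS.

**Further compounds**

F1 | step 6 | methyl (5R)-2-oxopentadecan-5-yl oxalate | CCCCCCCCCC[C@@H](OC(=O)C(=O)OC)CCC(C)=O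
F2 | step 6 | (6R)-4-acetyl-6-decyl-3-hydroxy-5,6-dihydro-2H-pyran-2-one | CCCCCCCCCC[C@@H]1CC(C(C)=O)=C(O)C(=O)O1
F3 | step 6 | (6R)-6-decyl-3-[(trimethylsilyl)oxy]-4-{1-[(trimethylsilyl)oxy]ethenyl}-5,6-dihydro-2H-pyran-2-one | CCCCCCCCCC[C@@H]1CC(C(=C)O[Si](C)(C)C)=C(O[Si](C)(C)C)C(=O)O1
F4 | step 6 | (6R)-6-decyl-3-[(trimethylsilyl)oxy]-4-{(3S)-3-[(trimethylsilyl)oxy]decanoyl}-5,6-dihydro-2H-pyran-2-one | CCCCCCCCCC[C@@H]1CC(C(=O)C[C@H](CCCCCCC)O[Si](C)(C)C)=C(O[Si](C)(C)C)C(=O)O1
F5 | step 4 | (5R)-pentadec-2-yn-5-ol | CCCCCCCCCC[C@@H](O)CC#CC
F6 | step 4 | (2R)-2-decyl-4-iodo-5-methyl-2,3-dihydrofuran | CCCCCCCCCC[C@@H]1CC(I)=C(C)O1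
F7 | step 3 | (5R)-5-decyl-2-methoxy-2-methyloxolane (both C-2 epimers) | CCCCCCCCCC[C@@H]1CCC(C)(OC)O1
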